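**Strategy.** The route rests on disconnecting the benzene ring (C4a, C5, C6, C7, C8, C8a) of the 6,7-dimethoxycoumarin half at C5–C6, C4a–C8a and C8–C8a. This ring carries the lactone oxygen O1 on C8a para to the C6 methoxy group, the 4-alkoxyphenol pattern of a Dötz benzannulation. In one operation a chromium methoxy(1-methoxyvinyl)carbene, one of its CO ligands and the terminal alkyne of an enyne ester that already bears the umbelliferone ether are joined to give the phenol ortho to a cis acrylate ester. The enyne is made with the ester cis to the alkyne by a Still–Gennari olefination, so that the pyranone closes by simple lactonisation.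

Key step: step 6

Assumption: the α-aryloxy bis(2,2,2-trifluoroethyl)phosphonate 4 is taken to follow the usual kinetic preference of such reagents (ester cis to the aldehyde-derived group); a minor geometric isomer would be removed by chromatography at the stage of 6.

Step 1
Reactants: 1 methyl 2-[bis(2,2,2-trifluoroethoxy)phosphoryl]acetate
Product: 2 methyl 2-[bis(2,2,2-trifluoroethoxy)phosphoryl]-2-diazoacetate
Conditions: 4-acetamidobenzenesulfonyl azide, DBU, MeCN, 0 °C to rt
Reagents that add atoms: 4-acetamidobenzenesulfonyl azide, CC(=O)Nc1ccc(cc1)S(=O)(=O)N=[N+]=[N-]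
Why: Regitz diazo transfer, in which the doubly activated methylene of 1 is deprotonated and takes the terminal N2 unit of the sulfonyl azide, as is routine for phosphonoacetates.

Step 2
Reactants: 2 methyl 2-[bis(2,2,2-trifluoroethoxy)phosphoryl]-2-diazoacetate; 3 umbelliferone
Product: 4 methyl 2-[bis(2,2,2-trifluoroethoxy)phosphoryl]-2-[(2-oxo-2H-chromen-7-yl)oxy]acetate (racemic)
Conditions: Rh2(OAc)4 (2 mol %), ClCH2CH2Cl, 80 °C, slow addition of 2
Reagents that add atoms: none
Why: Rhodium-carbenoid O–H insertion, in which the electrophilic carbenoid from 2 is captured by the phenol oxygen (oxonium ylide, then proton shift) and should ignore the electron-poor C3–C4 double bond of the coumarin; the new stereocentre forms as a racemate and is removed in step 3.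

Step 3
Reactants: 4 methyl 2-[bis(2,2,2-trifluoroethoxy)phosphoryl]-2-[(2-oxo-2H-chromen-7-yl)oxy]acetate; 5 3-(trimethylsilyl)prop-2-ynal
Product: 6 methyl (E)-2-[(2-oxo-2H-chromen-7-yl)oxy]-5-(trimethylsilyl)pent-2-en-4-ynoate
Conditions: KN(SiMe3)2, 18-crown-6, THF, −78 °C
Reagents that add atoms: none
Why: Still–Gennari olefination, in which the potassium anion of the trifluoroethyl phosphonate adds to the reactive ynal and the adduct collapses under kinetic control, placing the ester cis to the aldehyde-derived silylalkyne, which is the (E) isomer because the aryloxy group outranks the ester.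

Step 4
Reactants: 6 methyl (E)-2-[(2-oxo-2H-chromen-7-yl)oxy]-5-(trimethylsilyl)pent-2-en-4-ynoate
Product: 7 methyl (E)-2-[(2-oxo-2H-chromen-7-yl)oxy]pent-2-en-4-ynoate
Conditions: Bu4NF, AcOH, THF, 0 °C
Reagents that add atoms: none
Why: Fluoride-induced protodesilylation of the alkynylsilane, buffered with acetic acid so that the lactone, the methyl ester and the acceptor enyne meet no free base and the alkene geometry is kept.

Step 5
Reactants: 8 methyl vinyl ether; 9 hexacarbonylchromium
Product: 12 pentacarbonyl[methoxy(1-methoxyethenyl)carbene]chromium, via 1-methoxyvinyllithium 10 (not isolated), via lithium acylchromate 11 (not isolated)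
Conditions: t-BuLi, THF, −78 to 0 °C; then 9, THF, 0 °C to rt; then Me3OBF4, CH2Cl2, 0 °C
Reagents that add atoms: trimethyloxonium tetrafluoroborate, C[O+](C)C.F[B-](F)(F)F
Why: Fischer carbene synthesis, that is α-lithiation of the enol ether, addition of the vinyllithium to a CO ligand of Cr(CO)6 and O-methylation of the acylate, a sequence known for α-alkoxyalkenyl complexes made from lithiated dihydropyran and glycals.

Step 6
Reactants: 12 pentacarbonyl[methoxy(1-methoxyethenyl)carbene]chromium; 7 methyl (E)-2-[(2-oxo-2H-chromen-7-yl)oxy]pent-2-en-4-ynoate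
Product: 14 methyl (E)-3-(2-hydroxy-4,5-dimethoxyphenyl)-2-[(2-oxo-2H-chromen-7-yl)oxy]prop-2-enoate, via tricarbonylchromium arene complex 13 (not isolated)
Conditions: THF, 50 °C, argon; then air, EtOAc, rt, daylight
Reagents that add atoms: none
Why: Dötz benzannulation: loss of one CO from the zerovalent chromium complex 12 lets the terminal alkyne of 7 insert into the Cr=C bond with its unsubstituted carbon bonded to the carbene carbon (C5–C6), CO insertion gives a chromium-bound dienylketene (C4a–C8a), and ring closure onto the methylene carbon of the methoxyvinyl group (C8–C8a) followed by enolisation gives the phenol as its Cr(CO)3 complex 13, from which air oxidation should release 14. The closest known reactions are benzannulations of alkenyl(alkoxy)carbene chromium complexes, α-alkoxyalkenyl ones included, with terminal alkynes and conjugated enynes. The one new ring (C4a, C5, C6, C7, C8, C8a) closes by thermal 6π electrocyclisation of the dienylketene, and no stereocentre is formed. The step needs regioselective alkyne insertion, secured by the terminal alkyne, whose larger alkenyl substituent ends beside the CO-derived carbon C8a, and phenol formation over five-ring products, favoured by an alkenyl chromium complex in an ethereal solvent. The neutral conditions at 50 °C should leave the umbelliferone lactone, the methyl ester and the (E) double bond untouched.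

Step 7
Reactants: 14 methyl (E)-3-(2-hydroxy-4,5-dimethoxyphenyl)-2-[(2-oxo-2H-chromen-7-yl)oxy]prop-2-enoate
Product: 15 daphnoretin methyl ether (6,7-dimethoxy-3-[(2-oxo-2H-chromen-7-yl)oxy]-2H-chromen-2-one)
Conditions: camphor-10-sulfonic acid (10 mol %), toluene, 80 °C
Reagents that add atoms: none
Why: Acid-catalysed lactonisation (intramolecular transesterification), in which the C8a phenol lies cis to the methyl ester across the C3–C4 double bond and closes the pyranone with loss of methanol; any material already cyclised in step 6 is the target itself.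

**Compound list**
1 | methyl 2-[bis(2,2,2-trifluoroethoxy)phosphoryl]acetate | COC(=O)CP(=O)(OCC(F)(F)F)OCC(F)(F)F | starting material
2 | methyl 2-[bis(2,2,2-trifluoroethoxy)phosphoryl]-2-diazoacetate | COC(=O)C(=[N+]=[N-])P(=O)(OCC(F)(F)F)OCC(F)(F)F | intermediate
3 | umbelliferone (7-hydroxy-2H-chromen-2-one) | Oc1ccc2ccc(=O)oc2c1 | starting material
4 | methyl 2-[bis(2,2,2-trifluoroethoxy)phosphoryl]-2-[(2-oxo-2H-chromen-7-yl)oxy]acetate (racemic) | COC(=O)C(Oc1ccc2ccc(=O)oc2c1)P(=O)(OCC(F)(F)F)OCC(F)(F)F | intermediate
5 | 3-(trimethylsilyl)prop-2-ynal | C[Si](C)(C)C#CC=O | starting material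
6 | methyl (E)-2-[(2-oxo-2H-chromen-7-yl)oxy]-5-(trimethylsilyl)pent-2-en-4-ynoate (ester cis to the alkyne) | COC(=O)/C(Oc1ccc2ccc(=O)oc2c1)=C\C#C[Si](C)(C)C | intermediate
7 | methyl (E)-2-[(2-oxo-2H-chromen-7-yl)oxy]pent-2-en-4-ynoate (ester cis to the alkyne) | COC(=O)/C(Oc1ccc2ccc(=O)oc2c1)=C\C#C | intermediate
8 | methyl vinyl ether | COC=C | starting material
9 | hexacarbonylchromium, Cr(CO)6 | [Cr](=C=O)(=C=O)(=C=O)(=C=O)(=C=O)=C=O | starting material
10 | 1-methoxyvinyllithium (not isolated) | [Li]C(=C)OC | intermediate
11 | lithium pentacarbonyl[(1-methoxyethenyl)(oxido)carbene]chromate, the lithium acylchromate (not isolated) | [Li+].COC(=C)C([O-])=[Cr](=C=O)(=C=O)(=C=O)(=C=O)=C=O | intermediate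
12 | pentacarbonyl[methoxy(1-methoxyethenyl)carbene]chromium | COC(=C)C(OC)=[Cr](=C=O)(=C=O)(=C=O)(=C=O)=C=O | intermediate
13 | tricarbonyl{η6-methyl (E)-3-(2-hydroxy-4,5-dimethoxyphenyl)-2-[(2-oxo-2H-chromen-7-yl)oxy]prop-2-enoate}chromium, Cr(CO)3 bound to the new benzene ring (not isolated) | COC(=O)/C(Oc1ccc2ccc(=O)oc2c1)=C\c1cc(OC)c(OC)cc1O.[Cr](=C=O)(=C=O)=C=O | intermediate
14 | methyl (E)-3-(2-hydroxy-4,5-dimethoxyphenyl)-2-[(2-oxo-2H-chromen-7-yl)oxy]prop-2-enoate (ester cis to the aryl ring) | COC(=O)/C(Oc1ccc2ccc(=O)oc2c1)=C\c1cc(OC)c(OC)cc1O | intermediate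
15 | daphnoretin methyl ether, 6,7-dimethoxy-3-[(2-oxo-2H-chromen-7-yl)oxy]-2H-chromen-2-one | COc1cc2cc(Oc3ccc4ccc(=O)oc4c3)c(=O)oc2cc1OC | target

**Step count.** Total: 7 steps. Longest linear sequence: 6 steps (steps 1, 2, 3, 4, 6 and 7, from 1 to 15); the carbene branch (step 5) joins at step 6.

**Steps most likely to fail**

Step 6. Alkyne insertion may be slow for an enyne conjugated to an acceptor, so that decomposition of the carbene complex or oligomerisation of the alkyne competes. The chromium vinylcarbene may also be intercepted by the neighbouring cis ester carbonyl before CO insertion. The fallback buys the trioxygenated benzene ring and sets out from 3, returning at 15. Umbelliferone 3 would be O-alkylated with tert-butyl bromoacetate (K2CO3, acetone, reflux) to tert-butyl 2-[(2-oxo-2H-chromen-7-yl)oxy]acetate F1. Cleavage with CF3CO2H in CH2Cl2 would give 2-[(2-oxo-2H-chromen-7-yl)oxy]acetic acid F2. Perkin condensation of F2 with commercial 2-hydroxy-4,5-dimethoxybenzaldehyde (Ac2O, Et3N, 120 °C) should then give 15 directly, as is known for 3-aryloxycoumarins.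

Step 5. Metalation of the enol ether may be incomplete, leaving t-BuLi to attack Cr(CO)6, and the β-unsubstituted alkenyl carbene may oligomerise during methylation, chromatography and concentration. The fallback replaces O-alkylation by the acyloxycarbene alcoholysis route and sets out from 11, returning at 12. Crude 11 would be precipitated from water with Me4NBr as tetramethylammonium pentacarbonyl[(1-methoxyethenyl)(oxido)carbene]chromate F3, a storable salt that can be purified. F3 would be O-acylated with acetyl bromide in CH2Cl2 at −40 °C to pentacarbonyl[acetoxy(1-methoxyethenyl)carbene]chromium F4. Addition of methanol should then exchange acetate for methoxide and give 12 in solution, to be used in step 6 without concentration.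

Step 3. Geometric control may erode in the olefination, so that the ester ends up trans to the alkyne and the later phenol cannot lactonise. The fallback moves the control of geometry to the end of the route and sets out from 4, returning at 14. The olefination of 4 with 5 would be run for conversion only, and the isomer methyl (Z)-2-[(2-oxo-2H-chromen-7-yl)oxy]-5-(trimethylsilyl)pent-2-en-4-ynoate F5 would be desilylated as in step 4 to methyl (Z)-2-[(2-oxo-2H-chromen-7-yl)oxy]pent-2-en-4-ynoate F6. Benzannulation of F6 with 12 as in step 6 should give tricarbonyl{η6-methyl (Z)-3-(2-hydroxy-4,5-dimethoxyphenyl)-2-[(2-oxo-2H-chromen-7-yl)oxy]prop-2-enoate}chromium F7 and, after air oxidation, methyl (Z)-3-(2-hydroxy-4,5-dimethoxyphenyl)-2-[(2-oxo-2H-chromen-7-yl)oxy]prop-2-enoate F8. In this isomer the ester cannot reach the vinylcarbene. Irradiation of a dilute MeCN solution of F8 at 365 nm, the known photochemical trans-to-cis path from 2-hydroxycinnamates to coumarins, should isomerise it to 14, which closes to 15 as in step 7.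

**Further compounds**
F1 | step 6 | tert-butyl 2-[(2-oxo-2H-chromen-7-yl)oxy]acetate | CC(C)(C)OC(=O)COc1ccc2ccc(=O)oc2c1
F2 | step 6 | 2-[(2-oxo-2H-chromen-7-yl)oxy]acetic acid | OC(=O)COc1ccc2ccc(=O)oc2c1
F3 | step 5 | tetramethylammonium pentacarbonyl[(1-methoxyethenyl)(oxido)carbene]chromate | C[N+](C)(C)C.COC(=C)C([O-])=[Cr](=C=O)(=C=O)(=C=O)(=C=O)=C=O
F4 | step 5 | pentacarbonyl[acetoxy(1-methoxyethenyl)carbene]chromium | COC(=C)C(OC(C)=O)=[Cr](=C=O)(=C=O)(=C=O)(=C=O)=C=O
F5 | step 3 | methyl (Z)-2-[(2-oxo-2H-chromen-7-yl)oxy]-5-(trimethylsilyl)pent-2-en-4-ynoate | COC(=O)/C(Oc1ccc2ccc(=O)oc2c1)=C/C#C[Si](C)(C)C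
F6 | step 3 | methyl (Z)-2-[(2-oxo-2H-chromen-7-yl)oxy]pent-2-en-4-ynoate | COC(=O)/C(Oc1ccc2ccc(=O)oc2c1)=C/C#C
F7 | step 3 | tricarbonyl{η6-methyl (Z)-3-(2-hydroxy-4,5-dimethoxyphenyl)-2-[(2-oxo-2H-chromen-7-yl)oxy]prop-2-enoate}chromium | COC(=O)/C(Oc1ccc2ccc(=O)oc2c1)=C/c1cc(OC)c(OC)cc1O.[Cr](=C=O)(=C=O)=C=O
F8 | step 3 | methyl (Z)-3-(2-hydroxy-4,5-dimethoxyphenyl)-2-[(2-oxo-2H-chromen-7-yl)oxy]prop-2-enoate | COC(=O)/C(Oc1ccc2ccc(=O)oc2c1)=C/c1cc(OC)c(OC)cc1O
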